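**Plan**
- Retrosynthesis: the three prenyl termini are cut back to allyl groups (cross-metathesis), then the ester O–CH3 bond and the silyl ether, and finally the diaryl ether C–O bond of ring A together with its ring-to-carboxyl C–C bond, leaving a ring B phenol, 3-(allyloxy)benzyne and CO2.
- Enabling feature: in ring A (the benzoate ring) the ester-bearing carbon lies between the carbon that carries the prenyloxy group and the carbon that carries the diaryl ether oxygen. This is the pattern left when a nucleophile (the ring B phenoxide, at the ether carbon) and an electrophile (CO2, at the ester carbon) add across the triple bond of a 3-alkoxybenzyne.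
- Forward: the aryne precursor from 2-bromoresorcinol (steps 1–3); the ring B phenol from 5-bromo-2-hydroxy-4-methoxybenzaldehyde (steps 4–9); union of the two with CO2 (step 10); esterification, threefold allyl-to-prenyl metathesis and desilylation (steps 11–13).
- No ring is formed: both benzene rings are bought, and the two halves are joined first at the ether oxygen and then at the carboxyl carbon in one flask.
- Stereochemistry: the target has no stereocentre and no stereogenic double bond, so nothing has to be controlled.

Key step: step 10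

Remark: the three prenyl groups are carried as allyl groups up to step 12. The peracid of step 6 would epoxidise a trisubstituted prenyl alkene, and a prenyl ether beside the aryne could be intercepted by an intramolecular ene reaction. A monosubstituted alkene reacts far more slowly with peracid and has no hydrogen placed for the ene pathway.

**Route**

Step 1
Reactants: 1 2-bromobenzene-1,3-diol (2-bromoresorcinol)
Product: 2 2-bromo-1,3-bis(trimethylsilyloxy)benzene
Conditions: HMDS, THF, 70 °C; volatiles removed
Reagents that add atoms: hexamethyldisilazane, C[Si](C)(C)N[Si](C)(C)C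
Why: O-silylation of phenols by HMDS with loss of ammonia is clean and should give a bis(silyl ether) pure enough to use directly.

Step 2
Reactants: 2 2-bromo-1,3-bis(trimethylsilyloxy)benzene
Product: 6 3-hydroxy-2-(trimethylsilyl)phenyl trifluoromethanesulfonate, via aryllithium 3 (not isolated), via lithium phenoxide 4 (not isolated), via silyloxy triflate 5 (not isolated)
Conditions: n-BuLi, THF, −78 °C; Tf2O, −78 → 0 °C; then AcOH, MeOH–H2O, rt
Reagents that add atoms: trifluoromethanesulfonic anhydride, O=S(=O)(OS(=O)(=O)C(F)(F)F)C(F)(F)F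
Why: Bromine–lithium exchange gives aryllithium 3, one of whose two flanking silyl groups moves from oxygen to carbon (anionic retro-Brook rearrangement, the usual entry to 2-silylaryl triflates), so that the two resorcinol oxygens are told apart without statistics, phenoxide 4 is triflated and the remaining aryl silyl ether of 5 is hydrolysed by mild acid.

Step 3
Reactants: 6 3-hydroxy-2-(trimethylsilyl)phenyl trifluoromethanesulfonate
Product: 7 3-(allyloxy)-2-(trimethylsilyl)phenyl trifluoromethanesulfonate
Conditions: allyl alcohol, PPh3, DIAD, THF, 0 °C → rt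
Reagents that add atoms: allyl alcohol, C=CCO
Why: Mitsunobu etherification of a phenol with a primary allylic alcohol runs under essentially neutral conditions, so the phenol beside silicon and triflate is not held as a free phenoxide by an added base, which could otherwise set off silyl migration and early aryne release.

Step 4
Reactants: 8 5-bromo-2-hydroxy-4-methoxybenzaldehyde
Product: 9 5-allyl-2-hydroxy-4-methoxybenzaldehyde
Conditions: allylSnBu3, Pd(PPh3)4 (5 mol%), toluene, 100 °C; aqueous KF work-up
Reagents that add atoms: allyltributylstannane, C=CC[Sn](CCCC)(CCCC)CCCC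
Why: Migita–Kosugi–Stille coupling of an aryl bromide with an allylstannane tolerates the free phenol and the aldehyde, an allyl group raises no alpha/gamma question, and the coupling is placed before O-allylation so that no aryl allyl ether can ionise on zerovalent palladium.

Step 5
Reactants: 9 5-allyl-2-hydroxy-4-methoxybenzaldehyde
Product: 10 5-allyl-2-(allyloxy)-4-methoxybenzaldehyde
Conditions: allyl bromide, K2CO3, DMF, rt
Reagents that add atoms: allyl bromide, C=CCBr
Why: Williamson etherification of the salicylaldehyde phenol with an allylic bromide and K2CO3 is routine and fixes which of the two future catechol oxygens carries the alkenyl group.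

Step 6
Reactants: 10 5-allyl-2-(allyloxy)-4-methoxybenzaldehyde
Product: 12 5-allyl-2-(allyloxy)-4-methoxyphenol, via aryl formate 11 (not isolated)
Conditions: mCPBA (1.1 equiv), CH2Cl2, 0 °C; then K2CO3 (cat.), MeOH, rt
Reagents that add atoms: 3-chloroperoxybenzoic acid, OOC(=O)c1cccc(Cl)c1
Why: In this Dakin-type Baeyer–Villiger oxidation the ortho and para alkoxy groups make aryl migration fast, so the peracid should be consumed by the aldehyde well before it epoxidises the two monosubstituted alkenes, and formate 11 is cleaved by methanolysis.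

Step 7
Reactants: 12 5-allyl-2-(allyloxy)-4-methoxyphenol
Product: 13 6-allyl-3-(allyloxy)-2-hydroxy-5-methoxybenzaldehyde
Conditions: MgCl2, Et3N, (CH2O)n, MeCN, reflux; 1 M HCl work-up
Reagents that add atoms: paraformaldehyde (formaldehyde), C=O
Why: In the Casnati–Skattebøl ortho-formylation the magnesium phenoxide delivers formaldehyde only ortho to oxygen, and the single free ortho carbon, next to the C-allyl group, is the one that will carry the hydroxymethyl group of ring B.

Step 8
Reactants: 13 6-allyl-3-(allyloxy)-2-hydroxy-5-methoxybenzaldehyde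
Product: 14 3-allyl-6-(allyloxy)-2-(hydroxymethyl)-4-methoxyphenol
Conditions: NaBH4, MeOH–THF, 0 °C
Reagents that add atoms: none
Why: Hydride reduction with NaBH4 converts the aldehyde into the benzylic alcohol and leaves alkenes and ethers untouched.

Step 9
Reactants: 14 3-allyl-6-(allyloxy)-2-(hydroxymethyl)-4-methoxyphenol
Product: 15 3-allyl-6-(allyloxy)-4-methoxy-2-{[(triisopropylsilyl)oxy]methyl}phenol
Conditions: TIPSCl (1.05 equiv), imidazole, DMF, 0 °C → rt
Reagents that add atoms: chlorotriisopropylsilane, CC(C)[Si](Cl)(C(C)C)C(C)C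
Why: Chemoselective silylation is expected because the bulky silyl chloride should react with the primary benzylic alcohol faster than with the phenol, which is flanked on both sides and hydrogen-bonded.

Step 10
Reactants: 15 3-allyl-6-(allyloxy)-4-methoxy-2-{[(triisopropylsilyl)oxy]methyl}phenol; 7 3-(allyloxy)-2-(trimethylsilyl)phenyl trifluoromethanesulfonate; 16 carbon dioxide
Product: 21 2-(allyloxy)-6-[3-allyl-6-(allyloxy)-4-methoxy-2-{[(triisopropylsilyl)oxy]methyl}phenoxy]benzoic acid, via potassium phenoxide 17 (not isolated), via 3-(allyloxy)benzyne 18 (not isolated), via aryl potassium 19 (not isolated), via potassium carboxylate 20 (not isolated)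
Conditions: 15 (1.2 equiv), KH, THF, 0 °C; then KF, 18-crown-6, dry CO2 (1 atm), slow addition of 7, THF, 0 °C → rt; cold 1 M HCl to pH 3
Reagents that add atoms: none
Why: Proposed new method: fluoride attacks the trimethylsilyl group of 7 and triflate leaves to give aryne 18; phenoxide 17 adds to the aryne carbon remote from the allyloxy group, the future ether carbon of ring A, which places the charge of 19 on the carbon in between, beside the inductively withdrawing allyloxy oxygen, and this aryl anion is carboxylated by the dissolved CO2 to give 20. The closest known reaction types are the O-arylation of phenoxides by arynes released from 2-silylaryl triflates and the three-component coupling of arynes, amines and CO2 under KF and 18-crown-6; the union of a phenoxide, an aryne and CO2 has not been shown. No ring is closed and no stereocentre is formed. The step needs regioselective addition across the aryne and carboxylation in preference to protonation: the first is secured by the allyloxy group beside the triple bond, which distorts the aryne so that the remote carbon is the flatter and more electrophilic one, the second by the absence of any O–H or N–H donor (phenoxide made beforehand with KH, hydroxymethyl group silylated) and by the excess of CO2. Only O-arylation is possible because both ortho positions and the para position of the phenoxide are substituted, the allyl ether offers no hydrogen on the far side of its double bond for an intramolecular ene reaction with the aryne, and the phenoxide is kept in slight excess with slow addition of 7 so that carboxylate 20 does not consume a second aryne.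

Step 11
Reactants: 21 2-(allyloxy)-6-[3-allyl-6-(allyloxy)-4-methoxy-2-{[(triisopropylsilyl)oxy]methyl}phenoxy]benzoic acid
Product: 22 methyl 2-(allyloxy)-6-[3-allyl-6-(allyloxy)-4-methoxy-2-{[(triisopropylsilyl)oxy]methyl}phenoxy]benzoate
Conditions: MeI, K2CO3, DMF, rt
Reagents that add atoms: iodomethane, CI
Why: O-alkylation of the carboxylate (bimolecular substitution at the methyl group) is indifferent to the two ortho substituents that would block a Fischer esterification.

Step 12
Reactants: 22 methyl 2-(allyloxy)-6-[3-allyl-6-(allyloxy)-4-methoxy-2-{[(triisopropylsilyl)oxy]methyl}phenoxy]benzoate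
Product: 23 methyl 2-[4-methoxy-3-(3-methylbut-2-en-1-yl)-6-[(3-methylbut-2-en-1-yl)oxy]-2-{[(triisopropylsilyl)oxy]methyl}phenoxy]-6-[(3-methylbut-2-en-1-yl)oxy]benzoate
Conditions: second-generation Grubbs catalyst RuCl2(=CHPh)(H2IMes)(PCy3) (10 mol%), 2-methyl-2-butene–CH2Cl2, 35 °C, sealed vessel
Reagents that add atoms: 2-methyl-2-butene, CC=C(C)C
Why: Olefin cross-metathesis of terminal allyl groups with excess 2-methyl-2-butene is the standard conversion of allyl into prenyl, since the trisubstituted products do not re-enter the cycle and the large excess of the butene drives the exchange and suppresses homodimerisation and ring closure between the allyl groups.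

Step 13
Reactants: 23 methyl 2-[4-methoxy-3-(3-methylbut-2-en-1-yl)-6-[(3-methylbut-2-en-1-yl)oxy]-2-{[(triisopropylsilyl)oxy]methyl}phenoxy]-6-[(3-methylbut-2-en-1-yl)oxy]benzoate
Product: 24 methyl 2-[2-(hydroxymethyl)-4-methoxy-3-(3-methylbut-2-en-1-yl)-6-[(3-methylbut-2-en-1-yl)oxy]phenoxy]-6-[(3-methylbut-2-en-1-yl)oxy]benzoate (CNP0500611.0)
Conditions: TBAF, AcOH, THF, 0 °C → rt
Reagents that add atoms: none
Why: Fluoride-induced desilylation cleaves the primary silyl ether, and the AcOH buffer should keep the liberated alkoxide from attacking the neighbouring methyl ester.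

**Compound list**

1 | 2-bromobenzene-1,3-diol (2-bromoresorcinol) | Oc1cccc(O)c1Br | starting material
2 | 2-bromo-1,3-bis(trimethylsilyloxy)benzene | C[Si](C)(C)Oc1cccc(O[Si](C)(C)C)c1Br | intermediate
3 | 2,6-bis(trimethylsilyloxy)phenyllithium (not isolated) | [Li]c1c(O[Si](C)(C)C)cccc1O[Si](C)(C)C | intermediate
4 | lithium 2-(trimethylsilyl)-3-(trimethylsilyloxy)phenoxide (not isolated) | [Li+].[O-]c1cccc(O[Si](C)(C)C)c1[Si](C)(C)C | intermediate
5 | 2-(trimethylsilyl)-3-(trimethylsilyloxy)phenyl trifluoromethanesulfonate (not isolated) | C[Si](C)(C)Oc1cccc(OS(=O)(=O)C(F)(F)F)c1[Si](C)(C)C | intermediate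
6 | 3-hydroxy-2-(trimethylsilyl)phenyl trifluoromethanesulfonate | Oc1cccc(OS(=O)(=O)C(F)(F)F)c1[Si](C)(C)C | intermediate
7 | 3-(allyloxy)-2-(trimethylsilyl)phenyl trifluoromethanesulfonate | C=CCOc1cccc(OS(=O)(=O)C(F)(F)F)c1[Si](C)(C)C | intermediate
8 | 5-bromo-2-hydroxy-4-methoxybenzaldehyde | COc1cc(O)c(C=O)cc1Br | starting material
9 | 5-allyl-2-hydroxy-4-methoxybenzaldehyde | COc1cc(O)c(C=O)cc1CC=C | intermediate
10 | 5-allyl-2-(allyloxy)-4-methoxybenzaldehyde | COc1cc(OCC=C)c(C=O)cc1CC=C | intermediate
11 | 5-allyl-2-(allyloxy)-4-methoxyphenyl formate (not isolated) | COc1cc(OCC=C)c(OC=O)cc1CC=C | intermediate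
12 | 5-allyl-2-(allyloxy)-4-methoxyphenol | COc1cc(OCC=C)c(O)cc1CC=C | intermediate
13 | 6-allyl-3-(allyloxy)-2-hydroxy-5-methoxybenzaldehyde | O=Cc1c(O)c(OCC=C)cc(OC)c1CC=C | intermediate
14 | 3-allyl-6-(allyloxy)-2-(hydroxymethyl)-4-methoxyphenol | OCc1c(O)c(OCC=C)cc(OC)c1CC=C | intermediate
15 | 3-allyl-6-(allyloxy)-4-methoxy-2-{[(triisopropylsilyl)oxy]methyl}phenol | C=CCOc1cc(OC)c(CC=C)c(CO[Si](C(C)C)(C(C)C)C(C)C)c1O | intermediate
16 | carbon dioxide | O=C=O | starting material
17 | potassium 3-allyl-6-(allyloxy)-4-methoxy-2-{[(triisopropylsilyl)oxy]methyl}phenoxide (not isolated) | [K+].[O-]c1c(OCC=C)cc(OC)c(CC=C)c1CO[Si](C(C)C)(C(C)C)C(C)C | intermediate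
18 | 3-(allyloxy)benzyne (not isolated) | C=CCOC1=CC=CC#C1 | intermediate
19 | potassium 2-(allyloxy)-6-(aryloxy)phenyl anion, aryl = ring B of 15 (not isolated) | [K+].C=CCOc1cccc(Oc2c(OCC=C)cc(OC)c(CC=C)c2CO[Si](C(C)C)(C(C)C)C(C)C)[c-]1 | intermediate
20 | potassium 2-(allyloxy)-6-[3-allyl-6-(allyloxy)-4-methoxy-2-{[(triisopropylsilyl)oxy]methyl}phenoxy]benzoate (not isolated) | [K+].[O-]C(=O)c1c(OCC=C)cccc1Oc1c(OCC=C)cc(OC)c(CC=C)c1CO[Si](C(C)C)(C(C)C)C(C)C | intermediate
21 | 2-(allyloxy)-6-[3-allyl-6-(allyloxy)-4-methoxy-2-{[(triisopropylsilyl)oxy]methyl}phenoxy]benzoic acid | OC(=O)c1c(OCC=C)cccc1Oc1c(OCC=C)cc(OC)c(CC=C)c1CO[Si](C(C)C)(C(C)C)C(C)C | intermediate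
22 | methyl 2-(allyloxy)-6-[3-allyl-6-(allyloxy)-4-methoxy-2-{[(triisopropylsilyl)oxy]methyl}phenoxy]benzoate | COC(=O)c1c(OCC=C)cccc1Oc1c(OCC=C)cc(OC)c(CC=C)c1CO[Si](C(C)C)(C(C)C)C(C)C | intermediate
23 | methyl 2-[4-methoxy-3-(3-methylbut-2-en-1-yl)-6-[(3-methylbut-2-en-1-yl)oxy]-2-{[(triisopropylsilyl)oxy]methyl}phenoxy]-6-[(3-methylbut-2-en-1-yl)oxy]benzoate | COC(=O)c1c(OCC=C(C)C)cccc1Oc1c(OCC=C(C)C)cc(OC)c(CC=C(C)C)c1CO[Si](C(C)C)(C(C)C)C(C)C | intermediate
24 | methyl 2-[2-(hydroxymethyl)-4-methoxy-3-(3-methylbut-2-en-1-yl)-6-[(3-methylbut-2-en-1-yl)oxy]phenoxy]-6-[(3-methylbut-2-en-1-yl)oxy]benzoate (CNP0500611.0) | COC(=O)c1c(OCC=C(C)C)cccc1Oc1c(OCC=C(C)C)cc(OC)c(CC=C(C)C)c1CO | target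

**Step count**

Total: 13 steps. Longest linear sequence: 10 steps (steps 4–13); the aryne branch (steps 1–3) joins at step 10.

**Steps most likely to fail**

Step 10 (proposed new method). Aryl anion 19 may be protonated before it is carboxylated, for instance by proton transfer from the benzylic or allylic positions of ring B. The phenoxide may also be held back as its O-carbonate under CO2, or carboxylate 20 may add to a second aryne. The fallback uses known chemistry, sets out from 15 and returns at 21. Commercial 2-fluoro-6-hydroxybenzaldehyde (Oc1cccc(F)c1C=O) is O-allylated with allyl bromide and K2CO3 in DMF to 2-(allyloxy)-6-fluorobenzaldehyde F1. Phenol 15 then displaces the fluoride ortho to the formyl group (nucleophilic aromatic substitution, K2CO3, DMF, 100 °C) to give 2-(allyloxy)-6-[3-allyl-6-(allyloxy)-4-methoxy-2-{[(triisopropylsilyl)oxy]methyl}phenoxy]benzaldehyde F2. Pinnick oxidation (NaClO2, NaH2PO4, 2-methyl-2-butene, t-BuOH–H2O) converts F2 into acid 21. The diaryl ether bond is then formed by substitution instead of aryne addition, and the carboxyl carbon is bought at the aldehyde level.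

Step 12. Exchange may stay incomplete at one of the three termini, and ruthenium hydride formed from the catalyst may move the O-allyl double bonds into conjugation with oxygen, after which the groups are lost. The fallback sets out from 22 and returns at 23. Pd(PPh3)4 and morpholine in THF remove the two O-allyl groups, while the C-allyl group cannot ionise, and give methyl 2-[3-allyl-6-hydroxy-4-methoxy-2-{[(triisopropylsilyl)oxy]methyl}phenoxy]-6-hydroxybenzoate F3. Prenyl bromide (CC(C)=CCBr) and K2CO3 in DMF alkylate both phenols to give methyl 2-[3-allyl-4-methoxy-6-[(3-methylbut-2-en-1-yl)oxy]-2-{[(triisopropylsilyl)oxy]methyl}phenoxy]-6-[(3-methylbut-2-en-1-yl)oxy]benzoate F4. The one remaining C-allyl group, the best-precedented substrate for this exchange, is then converted with 2-methyl-2-butene and the second-generation Grubbs catalyst RuCl2(=CHPh)(H2IMes)(PCy3) to reach 23.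

Step 9. The phenol may be silylated in competition with the benzylic alcohol, or the silyl group may move between the two oxygens. The fallback sets out from 14 and returns at 15. Both hydroxyl groups are silylated with TIPSOTf and 2,6-lutidine in CH2Cl2 to [3-allyl-6-(allyloxy)-4-methoxy-2-{[(triisopropylsilyl)oxy]methyl}phenoxy]triisopropylsilane F5. The aryl silyl ether, whose phenoxide is the better leaving group and which is therefore far more labile to base than the alkyl one, is then cleaved with KOH in MeOH–THF at rt to return to 15.

Further compounds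
F1 | step 10 | 2-(allyloxy)-6-fluorobenzaldehyde | C=CCOc1cccc(F)c1C=O
F2 | step 10 | 2-(allyloxy)-6-[3-allyl-6-(allyloxy)-4-methoxy-2-{[(triisopropylsilyl)oxy]methyl}phenoxy]benzaldehyde | O=Cc1c(OCC=C)cccc1Oc1c(OCC=C)cc(OC)c(CC=C)c1CO[Si](C(C)C)(C(C)C)C(C)C
F3 | step 12 | methyl 2-[3-allyl-6-hydroxy-4-methoxy-2-{[(triisopropylsilyl)oxy]methyl}phenoxy]-6-hydroxybenzoate | COC(=O)c1c(O)cccc1Oc1c(O)cc(OC)c(CC=C)c1CO[Si](C(C)C)(C(C)C)C(C)C
F4 | step 12 | methyl 2-[3-allyl-4-methoxy-6-[(3-methylbut-2-en-1-yl)oxy]-2-{[(triisopropylsilyl)oxy]methyl}phenoxy]-6-[(3-methylbut-2-en-1-yl)oxy]benzoate | COC(=O)c1c(OCC=C(C)C)cccc1Oc1c(OCC=C(C)C)cc(OC)c(CC=C)c1CO[Si](C(C)C)(C(C)C)C(C)C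
F5 | step 9 | [3-allyl-6-(allyloxy)-4-methoxy-2-{[(triisopropylsilyl)oxy]methyl}phenoxy]triisopropylsilane | C=CCOc1cc(OC)c(CC=C)c(CO[Si](C(C)C)(C(C)C)C(C)C)c1O[Si](C(C)C)(C(C)C)C(C)C
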